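## Structural features

The target is a dibenzylbutyrolactone: one γ-lactone ring (O1, C2 carbonyl, C3, C4, C5) with a 3,4-dimethoxybenzyl group (ring A) on C3 and a 3,4,5-trimethoxybenzyl group (ring B) on C4. C3 and C4 are adjacent stereocentres, both R, and the two benzyl groups are trans. C3 is α to the lactone carbonyl and can be epimerised, and trans is the more stable arrangement, so C3 can be settled under thermodynamic control once C4 is fixed. C4 has no acidifying neighbour and lies between three sp3 carbons (C3, C5 and the ring B CH2). It is the real difficulty: one absolute centre that must be made under reagent control. The fragile parts are the lactone (hydroxide, alkoxide, strong nucleophiles) and the two electron-rich arenes (strong oxidants, strong acid). The key step uses the oxygen at position 4 of ring B, para to the CH2 bonded to C4. With that oxygen as a free phenol, this CH2 is the exocyclic carbon of a 2,6-dimethoxy-para-quinone methide, which can be joined to C4 while C4 is the α carbon of an aldehyde. Ring A has no such handle and enters as a benzyl halide on a malonate carbon that becomes C3 and brings C2 and one sacrificial ester.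

## Logic of the disconnections

13 to 12: a methoxycarbonyl group is added back at C3 (the C3–CO2Me bond). This makes C3 a quaternary, malonate-derived carbon, so the only centre needing absolute control is C4. The forward dealkoxycarbonylation must protonate the lactone enolate to leave the C3 benzyl trans to the C4 substituent, which is also the thermodynamic outcome.

12 to 11: the O–CH3 bond of the 4-methoxy group of ring B is cut. The free phenol is what makes ring B a latent quinone methide. The forward step must methylate a phenol flanked by two methoxy groups without opening the lactone.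

11 to 9 (through 10): the acyl O1–C2 bond is cut and C5 is raised to the aldehyde level. This reveals two constitutionally equivalent esters and places C4 α to an aldehyde, where amine catalysis can act. The forward reduction must be fast, must not epimerise C4 and must leave the esters alone; closure on either ester gives the same constitution.

9 to 5 and 8: the bond between C4 and the ring B CH2 is cut, next to the only centre that needs reagent control. The aldehyde α carbon is the donor (as an enamine) and the benzylic carbon is the acceptor through the para oxygen. Two achiral fragments of similar size result. The forward step needs catalyst-controlled facial selectivity, C-alkylation in preference to N- or O-alkylation, and release of 8 at a rate the hindered enamine can match.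

8 to 7 to 6: the benzylic C–S bond of 7 is cut. 7 is a bench-stable store of 8 that opens under base, which the amine catalyst tolerates, and it comes from 6 in one operation. The forward step must substitute the benzylic hydroxyl at sulfur without self-condensation of 6.

5 to 3 (through 4): the aldehyde is traced to a terminal alkene (the C=C bond of the allyl group), which serves as a masked formylmethyl group. The forward cleavage must spare the electron-rich ring A.

3 to 1 and 2: the bond between the malonate carbon and the ring A CH2 is cut. 1 has a single acidic hydrogen, so the alkylation can only give the quaternary product. The forward step needs only a clean SN2 reaction with a reactive benzylic bromide.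

## Other disconnections considered

Alternative 1: The cut takes ring A apart at the two bonds that join the alkyne-derived carbons to the rest of the ring. It leaves the terminal alkyne of the propargyl lactone A2, (3R,4R)-3-(prop-2-yn-1-yl)-4-(3,4,5-trimethoxybenzyl)dihydrofuran-2(3H)-one, and the diene A3, 2,3-dimethoxybuta-1,3-diene. Forward, CoBr2(dppe) reduced by Zn with ZnI2 as activator would join A2 and A3 in a formal [4+2] cycloaddition to the 1,4-cyclohexadiene A1, (3R,4R)-3-[(4,5-dimethoxycyclohexa-1,4-dien-1-yl)methyl]-4-(3,4,5-trimethoxybenzyl)dihydrofuran-2(3H)-one, and a dehydrogenation would give ring A.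
- In favour: the conditions are neutral and should leave the lactone and both stereocentres alone. A3 is symmetric, so there is no regiochemical question. Ring A could be varied late.
- Against: A2 already holds both stereocentres, so the key step does nothing for the stereochemical problem. It builds, in three operations (propargylation, cycloaddition, dehydrogenation), an arene that can be bought as 2 and attached in one. A3 and A1 are enol ethers and sensitive to acid and water. The dehydrogenation must not touch two activated benzylic CH2 groups.
- Comparison: on structure, the chosen plan spends its key step on C4, and this one spends it on a ring without stereochemistry. On mechanism, the cobalt cycloaddition is an established reaction type for terminal alkynes and 2,3-disubstituted dienes; on precedent it is the better of the two. On step economy it is worse, because its steps come on top of whatever makes A2.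

Alternative 2: The cut removes both exocyclic bonds at once, C4–C(benzylic, ring B) and C3–CH2(ring A). It leads to the butenolide A5, (5R)-5-(l-menthyloxy)furan-2(5H)-one, the dithiane A6, 2-(3,4,5-trimethoxyphenyl)-1,3-dithiane, and 2. Forward, A6 lithiated with n-BuLi would add to C4 of A5 anti to the acetal substituent. The lithium enolate would then be benzylated by 2 anti to the new C4 group, giving A4, the 3,4-trans-4,5-trans (3R,4R,5R) adduct. Desulfurisation with Raney Ni and reductive removal of the acetal (hydride under basic conditions, then acid, so that C5 becomes CH2 and the ring recloses) would finish the synthesis.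
- In favour: both stereocentres are set in one flask under substrate control, and the trans relationship at C3/C4 is favoured both kinetically and thermodynamically. The reaction type is established for lignan lactones. Checking the descriptors shows that the 5R acetal leads to the 3R,4R target.
- Against: the auxiliary is stoichiometric and is discarded. The step needs cryogenic organolithium chemistry and a large excess of Raney Ni. The benzylic carbon of ring B reaches the CH2 level only after desulfurisation.
- Comparison: on structure it is more convergent than the chosen plan, since it forms two bonds and two centres in one step against one of each. On mechanism it relies on known chemistry throughout and is the better plan for reliability. On step economy it is about equal (about six operations in all). The chosen plan is ahead only in using a catalytic source of chirality and avoiding sulfur and nickel waste.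

Alternative 3: The cut is the O1–C5 bond. The lactone becomes the prochiral cyclobutanone A8, 3-(3,4,5-trimethoxybenzyl)cyclobutanone. Forward, aqueous H2O2 and a chiral phosphoric acid would effect a Baeyer–Villiger oxidation in which one of the two enantiotopic CH2 groups migrates, giving A7, (R)-4-(3,4,5-trimethoxybenzyl)dihydrofuran-2(3H)-one. Enolate benzylation of A7 with 2, trans to the C4 substituent, would give the target directly. A8 would come from the allylarene A9, 5-allyl-1,2,3-trimethoxybenzene, by a ketene [2+2] cycloaddition and dehalogenation.
- In favour: it is the shortest route (about five operations). The oxidant is benign and the chirality source is catalytic. Trans-selective alkylation of a 4-substituted butyrolactone enolate is a standard endgame. There is no sacrificial ester and no phenol to re-methylate.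
- Against: the catalyst must tell apart two ring CH2 groups that differ only through a flexible benzyl group one carbon away, so enantiocontrol is expected to be less dependable than with 3-aryl cyclobutanones. The lactone is unlikely to offer an easy way of upgrading its enantiopurity. The enolate benzylation can over-alkylate.
- Comparison: on step economy it is better than the chosen plan. On mechanism it is also better placed, because its key reaction type is known for 3-substituted cyclobutanones. On use of catalysis the two are equal. On structure, the chosen plan creates C4 at the reacting carbon itself, next to the catalyst's shielding group, where facial control is usually stronger than remote desymmetrisation, but it pays with two extra steps and an unproven key step.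

Key step: step 4

Remarks on the chemistry (assumptions and corrections):
- **Catalyst hand.** The (R) enantiomer of the diarylprolinol silyl ether is required. The quaternary malonate carbon outranks the incoming benzylic CH2, so the descriptor pairing is the reverse of the usual one for Michael additions of simple aldehydes.
- **C3 stereochemistry.** C3 is not stereochemically silent throughout. Once the lactone closes (11, 12) it is a quaternary stereocentre, formed as a mixture of epimers that is erased in step 7. The SMILES of 11 and 12 therefore leave C3 open.
- **Methide release.** A primary benzylic alcohol such as 6 ionises only under acid strong enough to protonate the amine catalyst. So 6 is first stored as sulfone 7, from which base releases 8 slowly.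
- **Starting material.** 1 is bought already allylated. This saves one alkylation and removes any risk of dialkylation.
- **Numbering.** Catalyst-bound species (enamine, iminium ion) are treated as part of the catalytic cycle and are not numbered.

## Route

Step 1
Reactants: 1 dimethyl allylmalonate [dimethyl 2-(prop-2-en-1-yl)propanedioate]; 2 3,4-dimethoxybenzyl bromide [4-(bromomethyl)-1,2-dimethoxybenzene]
Product: 3 dimethyl 2-allyl-2-(3,4-dimethoxybenzyl)malonate
Conditions: NaH (1.1 equiv), THF/DMF 4:1, 0 °C; then 2 (1.05 equiv, used promptly), 0 °C → rt
Reagents that add atoms: none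
Why: Malonate alkylation (SN2) of the sodium enolate of 1 with a reactive benzylic bromide; 1 has one acidic hydrogen, so only the quaternary product can form, and no stereocentre arises.

Step 2
Reactants: 3 dimethyl 2-allyl-2-(3,4-dimethoxybenzyl)malonate
Product: 5 dimethyl 2-(3,4-dimethoxybenzyl)-2-(2-oxoethyl)malonate, via vicinal diol 4 (not isolated)
Conditions: OsO4 (2 mol%), NaIO4 (4 equiv), 2,6-lutidine (2 equiv), 1,4-dioxane/H2O 3:1, rt
Reagents that add atoms: osmium tetroxide (OsO4), O=[Os](=O)(=O)=O; sodium periodate (NaIO4), [Na+].[O-]I(=O)(=O)=O
Why: Lemieux–Johnson oxidation: catalytic OsO4 dihydroxylates the terminal alkene to 4, and NaIO4 cleaves the glycol and regenerates OsO4; 2,6-lutidine limits over-oxidation, and the veratryl ring and the esters should be inert.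

Step 3
Reactants: 6 syringyl alcohol [4-(hydroxymethyl)-2,6-dimethoxyphenol]
Product: 7 2,6-dimethoxy-4-{[(4-methylphenyl)sulfonyl]methyl}phenol (syringyl p-tolyl sulfone)
Conditions: p-MeC6H4SO2Na (1.5 equiv), HCO2H/H2O 1:1, rt; precipitate filtered off
Reagents that add atoms: sodium p-toluenesulfinate, Cc1ccc(cc1)S(=O)[O-].[Na+]
Why: SN1-type substitution: in aqueous formic acid 6 ionises to the 4-hydroxy-3,5-dimethoxybenzyl cation, which the soft sulfinate captures at sulfur to give the sulfone; precipitation removes the product from the acid and from further benzylation, as in the usual preparation of arylsulfonyl stores of quinone methides.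

Step 4
Reactants: 5 dimethyl 2-(3,4-dimethoxybenzyl)-2-(2-oxoethyl)malonate; 7 2,6-dimethoxy-4-{[(4-methylphenyl)sulfonyl]methyl}phenol
Product: 9 dimethyl 2-(3,4-dimethoxybenzyl)-2-[(2R)-1-(4-hydroxy-3,5-dimethoxyphenyl)-3-oxopropan-2-yl]malonate, via syringyl quinone methide 8 (not isolated)
Conditions: (R)-2-[diphenyl(trimethylsilyloxy)methyl]pyrrolidine (20 mol%), powdered K2CO3 (1.5 equiv), CH2Cl2, 0 °C → rt, 7 (1.3 equiv) added in portions; filtered through a short silica pad and used at once
Reagents that add atoms: none
Why: Proposed new method: K2CO3 deprotonates the phenol of 7 and the phenoxide expels p-toluenesulfinate by 1,6-elimination, releasing 8 slowly, while 5 condenses with the amine to the (E)-enamine, whose α carbon adds to the exocyclic CH2 of 8; rearomatisation to the phenoxide makes the C–C bond formation irreversible and hydrolysis of the iminium ion returns the catalyst. The closest known reaction types are the diarylprolinol silyl ether catalysed 1,6-addition of aldehydes to δ-aryl para-quinone methides and the amine-catalysed α-alkylation of aldehydes by electrophiles released with base from arylsulfonyl precursors; neither has been shown with a δ-unsubstituted methide or a β-quaternary aldehyde. No ring closes. The one new stereocentre is the aldehyde α carbon (the future C4): the C(Ph)2OSiMe3 group blocks one face of the s-trans (E)-enamine, and the (R) catalyst is the one expected to give the (R) centre. The step needs C-alkylation in preference to N- or O-alkylation and a single alkylation: the methide terminus is unsubstituted and small enough for the neopentyl-type enamine, amine and phenoxide adducts of 8 can revert whereas the C-adduct cannot, and the α-branched product forms an enamine only slowly, which guards the new centre against epimerisation and a second alkylation.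

Step 5
Reactants: 9 dimethyl 2-(3,4-dimethoxybenzyl)-2-[(2R)-1-(4-hydroxy-3,5-dimethoxyphenyl)-3-oxopropan-2-yl]malonate
Product: 11 methyl (4R)-3-(3,4-dimethoxybenzyl)-4-(4-hydroxy-3,5-dimethoxybenzyl)-2-oxotetrahydrofuran-3-carboxylate (both C3 epimers), via hydroxy diester 10 (not isolated)
Conditions: NaBH4 (1 equiv), MeOH, −10 → 0 °C, 20 min; then 1 M HCl to pH 3, rt
Reagents that add atoms: none
Why: Chemoselective hydride reduction of the aldehyde (the hindered, non-enolisable malonate esters react far more slowly at this temperature), followed by lactonisation of 10 onto either of the two equivalent esters (5-exo-trig acyl substitution, helped by the quaternary carbon); the C4 centre is then no longer α to a carbonyl and is configurationally secure, and the new C3 centre is of no consequence.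

Step 6
Reactants: 11 methyl (4R)-3-(3,4-dimethoxybenzyl)-4-(4-hydroxy-3,5-dimethoxybenzyl)-2-oxotetrahydrofuran-3-carboxylate
Product: 12 methyl (4R)-3-(3,4-dimethoxybenzyl)-2-oxo-4-(3,4,5-trimethoxybenzyl)tetrahydrofuran-3-carboxylate (both C3 epimers)
Conditions: MeI (3 equiv), K2CO3 (2 equiv), dry acetone, 45 °C
Reagents that add atoms: iodomethane, CI
Why: Williamson ether synthesis on the phenoxide; C3 is quaternary, so there is no enolate to C-methylate, and anhydrous carbonate in acetone should leave the lactone closed.

Step 7
Reactants: 12 methyl (4R)-3-(3,4-dimethoxybenzyl)-2-oxo-4-(3,4,5-trimethoxybenzyl)tetrahydrofuran-3-carboxylate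
Product: 13 (3R,4R)-3-(3,4-dimethoxybenzyl)-4-(3,4,5-trimethoxybenzyl)dihydrofuran-2(3H)-one (target)
Conditions: LiCl (3 equiv), H2O (2 equiv), DMSO, 150 °C
Reagents that add atoms: none
Why: Krapcho dealkoxycarbonylation: chloride demethylates the ester by SN2, the carboxylate loses CO2, and water protonates the lactone enolate; C3 is set here, by protonation under conditions where it can equilibrate to the more stable trans (3R,4R) lactone, while C4 is untouched.

## Compound list

1 | dimethyl allylmalonate | C=CCC(C(=O)OC)C(=O)OC | starting material
2 | 3,4-dimethoxybenzyl bromide | COc1ccc(CBr)cc1OC | starting material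
3 | dimethyl 2-allyl-2-(3,4-dimethoxybenzyl)malonate | C=CCC(Cc1ccc(OC)c(OC)c1)(C(=O)OC)C(=O)OC | intermediate
4 | dimethyl 2-(3,4-dimethoxybenzyl)-2-(2,3-dihydroxypropyl)malonate (racemic at the carbinol carbon) | OCC(O)CC(Cc1ccc(OC)c(OC)c1)(C(=O)OC)C(=O)OC | intermediate
5 | dimethyl 2-(3,4-dimethoxybenzyl)-2-(2-oxoethyl)malonate | COC(=O)C(CC=O)(Cc1ccc(OC)c(OC)c1)C(=O)OC | intermediate
6 | syringyl alcohol, 4-(hydroxymethyl)-2,6-dimethoxyphenol | COc1cc(CO)cc(OC)c1O | starting material
7 | 2,6-dimethoxy-4-{[(4-methylphenyl)sulfonyl]methyl}phenol | COc1cc(CS(=O)(=O)c2ccc(C)cc2)cc(OC)c1O | intermediate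
8 | 2,6-dimethoxy-4-methylidenecyclohexa-2,5-dien-1-one (syringyl quinone methide) | C=C1C=C(OC)C(=O)C(OC)=C1 | intermediate
9 | dimethyl 2-(3,4-dimethoxybenzyl)-2-[(2R)-1-(4-hydroxy-3,5-dimethoxyphenyl)-3-oxopropan-2-yl]malonate | O=C[C@H](Cc1cc(OC)c(O)c(OC)c1)C(C(=O)OC)(C(=O)OC)Cc1ccc(OC)c(OC)c1 | intermediate
10 | dimethyl 2-(3,4-dimethoxybenzyl)-2-[(2R)-1-hydroxy-3-(4-hydroxy-3,5-dimethoxyphenyl)propan-2-yl]malonate | OC[C@H](Cc1cc(OC)c(O)c(OC)c1)C(C(=O)OC)(C(=O)OC)Cc1ccc(OC)c(OC)c1 | intermediate
11 | methyl (4R)-3-(3,4-dimethoxybenzyl)-4-(4-hydroxy-3,5-dimethoxybenzyl)-2-oxotetrahydrofuran-3-carboxylate (C3 epimers) | COC(=O)C1(Cc2ccc(OC)c(OC)c2)C(=O)OC[C@@H]1Cc3cc(OC)c(O)c(OC)c3 | intermediate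
12 | methyl (4R)-3-(3,4-dimethoxybenzyl)-2-oxo-4-(3,4,5-trimethoxybenzyl)tetrahydrofuran-3-carboxylate (C3 epimers) | COC(=O)C1(Cc2ccc(OC)c(OC)c2)C(=O)OC[C@@H]1Cc3cc(OC)c(OC)c(OC)c3 | intermediate
13 | (3R,4R)-3-(3,4-dimethoxybenzyl)-4-(3,4,5-trimethoxybenzyl)dihydrofuran-2(3H)-one | COc1ccc(C[C@H]2C(=O)OC[C@@H]2Cc2cc(OC)c(OC)c(OC)c2)cc1OC | target

## Step count and least certain steps

Total step count: 7. Longest linear sequence: 6 steps (steps 1, 2, 4, 5, 6, 7, starting from 1); step 3 is a one-step side branch.

**Step 4 (key step, new method).** The C–C bond formation from the β-quaternary enamine may be slower than self-condensation of the methide or its capture by the catalyst nitrogen, so the catalyst is alkylated and conversion stalls. Facial discrimination with so large a group on the enamine carbon is untested. The product may also epimerise on the basic solid before it is reduced.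
Fallback (known chemistry; sets out from 5, returns at 12). 5 is condensed with (S)-1-amino-2-(methoxymethyl)pyrrolidine to the SAMP hydrazone F1. Deprotonation with LiN(iPr)2 in THF at −78 °C and alkylation of the azaenolate with purchased 3,4,5-trimethoxybenzyl bromide (SAMP-hydrazone alkylation, Enders alkylation) should give the α-benzylated hydrazone F2. By the usual topicity of these azaenolates the (S) auxiliary is expected to give the (R) centre here, and the enantiomeric auxiliary is available if correlation shows otherwise. Two-phase cleavage with aqueous oxalic acid and ether releases the trimethoxy aldehyde F3 and returns the auxiliary. NaBH4 in MeOH followed by acid, as in step 5, passes through the hydroxy diester F4 and closes to 12. 12 already carries the third methoxy group, so step 6 is not needed.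

**Step 7.** At 150 °C chloride or hydroxide may open the lactone, and protonation of the enolate may not be fully trans-selective.
Fallback (sets out from 12, returns at 13). KOH in aqueous MeOH at reflux opens the lactone and hydrolyses the ester to the hydroxy malonic acid F5 (as its dipotassium salt). Acidification recloses the ring to the lactone acid F6, which should lose CO2 when heated in toluene and give 13. A short treatment with DBU would move any cis isomer to trans.

**Step 2.** The transient diol may close onto a neighbouring ester faster than periodate cleaves it, which removes the glycol and stalls the cleavage. Over-oxidation of the aldehyde is a lesser concern.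
Fallback (sets out from 2, returns at 5, bypassing 1, 3 and 4). Purchased dimethyl malonate is alkylated (NaH, DMF, 90 °C) with purchased bromoacetaldehyde dimethyl acetal to the acetal malonate F7. A second alkylation with 2 (NaH, THF/DMF) gives the quaternary acetal F8. Aqueous acid (1 M HCl, acetone, rt) unmasks 5 with no oxidation step.

**Step 6.** O-Alkylation of the doubly ortho-flanked phenoxide may be slow. That leaves time for carbonate or adventitious hydroxide to attack the non-enolisable α-acyl lactone, by ring opening or retro-Claisen loss of the ester.
Fallback (sets out from 11, returns at 13). The order is reversed. The Krapcho conditions of step 7 are applied to 11 to give the phenolic lactone F9. Its simple lactone tolerates MeI and K2CO3 in acetone, and methylation then gives 13.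

## Further compounds

F1 | step 4 | dimethyl 2-(3,4-dimethoxybenzyl)-2-[(2E)-2-{[(2S)-2-(methoxymethyl)pyrrolidin-1-yl]imino}ethyl]malonate (SAMP hydrazone) | COC[C@@H]1CCCN1/N=C/CC(Cc2ccc(OC)c(OC)c2)(C(=O)OC)C(=O)OC
F2 | step 4 | dimethyl 2-(3,4-dimethoxybenzyl)-2-[(1E,2R)-1-{[(2S)-2-(methoxymethyl)pyrrolidin-1-yl]imino}-3-(3,4,5-trimethoxyphenyl)propan-2-yl]malonate (α-benzylated hydrazone) | COC[C@@H]1CCCN1/N=C/[C@H](Cc2cc(OC)c(OC)c(OC)c2)C(Cc3ccc(OC)c(OC)c3)(C(=O)OC)C(=O)OC
F3 | step 4 | dimethyl 2-(3,4-dimethoxybenzyl)-2-[(2R)-1-oxo-3-(3,4,5-trimethoxyphenyl)propan-2-yl]malonate (trimethoxy aldehyde) | O=C[C@H](Cc1cc(OC)c(OC)c(OC)c1)C(C(=O)OC)(C(=O)OC)Cc1ccc(OC)c(OC)c1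
F4 | step 4 | dimethyl 2-(3,4-dimethoxybenzyl)-2-[(2R)-1-hydroxy-3-(3,4,5-trimethoxyphenyl)propan-2-yl]malonate (hydroxy diester) | OC[C@H](Cc1cc(OC)c(OC)c(OC)c1)C(C(=O)OC)(C(=O)OC)Cc1ccc(OC)c(OC)c1
F5 | step 7 | 2-(3,4-dimethoxybenzyl)-2-[(2R)-1-hydroxy-3-(3,4,5-trimethoxyphenyl)propan-2-yl]malonic acid (hydroxy malonic acid) | OC[C@H](Cc1cc(OC)c(OC)c(OC)c1)C(C(=O)O)(C(=O)O)Cc1ccc(OC)c(OC)c1
F6 | step 7 | (4R)-3-(3,4-dimethoxybenzyl)-2-oxo-4-(3,4,5-trimethoxybenzyl)tetrahydrofuran-3-carboxylic acid (lactone acid, C3 epimers) | OC(=O)C1(Cc2ccc(OC)c(OC)c2)C(=O)OC[C@@H]1Cc3cc(OC)c(OC)c(OC)c3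
F7 | step 2 | dimethyl 2-(2,2-dimethoxyethyl)malonate (acetal malonate) | COC(=O)C(CC(OC)OC)C(=O)OC
F8 | step 2 | dimethyl 2-(3,4-dimethoxybenzyl)-2-(2,2-dimethoxyethyl)malonate (quaternary acetal) | COC(=O)C(CC(OC)OC)(Cc1ccc(OC)c(OC)c1)C(=O)OC
F9 | step 6 | (3R,4R)-3-(3,4-dimethoxybenzyl)-4-(4-hydroxy-3,5-dimethoxybenzyl)dihydrofuran-2(3H)-one (phenolic lactone) | COc1ccc(C[C@H]2C(=O)OC[C@@H]2Cc2cc(OC)c(O)c(OC)c2)cc1OC
A1 | alternative 1 | (3R,4R)-3-[(4,5-dimethoxycyclohexa-1,4-dien-1-yl)methyl]-4-(3,4,5-trimethoxybenzyl)dihydrofuran-2(3H)-one | COC1=C(OC)CC(C[C@H]2C(=O)OC[C@@H]2Cc2cc(OC)c(OC)c(OC)c2)=CC1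
A2 | alternative 1 | (3R,4R)-3-(prop-2-yn-1-yl)-4-(3,4,5-trimethoxybenzyl)dihydrofuran-2(3H)-one | C#CC[C@H]1C(=O)OC[C@@H]1Cc2cc(OC)c(OC)c(OC)c2
A3 | alternative 1 | 2,3-dimethoxybuta-1,3-diene | C=C(OC)C(=C)OC
A4 | alternative 2 | (3R,4R,5R)-3,4-trans-4,5-trans-3-(3,4-dimethoxybenzyl)-5-(l-menthyloxy)-4-[2-(3,4,5-trimethoxyphenyl)-1,3-dithian-2-yl]dihydrofuran-2(3H)-one | C[C@@H]1CC[C@H]([C@@H](C1)O[C@@H]2OC(=O)[C@H](Cc3ccc(OC)c(OC)c3)[C@H]2C4(c3cc(OC)c(OC)c(OC)c3)SCCCS4)C(C)C
A5 | alternative 2 | (5R)-5-(l-menthyloxy)furan-2(5H)-one | C[C@@H]1CC[C@H]([C@@H](C1)O[C@@H]2OC(=O)C=C2)C(C)C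
A6 | alternative 2 | 2-(3,4,5-trimethoxyphenyl)-1,3-dithiane | COc1cc(cc(OC)c1OC)C1SCCCS1
A7 | alternative 3 | (R)-4-(3,4,5-trimethoxybenzyl)dihydrofuran-2(3H)-one | O=C1C[C@@H](Cc2cc(OC)c(OC)c(OC)c2)CO1
A8 | alternative 3 | 3-(3,4,5-trimethoxybenzyl)cyclobutanone | O=C1CC(Cc2cc(OC)c(OC)c(OC)c2)C1
A9 | alternative 3 | 5-allyl-1,2,3-trimethoxybenzene | C=CCc1cc(OC)c(OC)c(OC)c1
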